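The dawn flask held 3.33 times the substrate of the noon flask, yet at 28 s it had made 1.90 times the target, so the rate levels off as substrate rises.

| setting | midnight | noon | dusk | dawn | autumn |
|---|---|---|---|---|---|
| substrate | 0.800 M | 0.480 M | 0.800 M | 1.60 M | 2.00 M |
| catalyst | 0.00160 M | 0.00160 M | 0.00240 M | 0.00160 M | 0.00160 M |
| time |  |  |  |  | 120 s |

| midnight run: time / s | midnight run: [target] / M | noon run: time / s | noon run: [target] / M | dusk run: time / s | dusk run: [target] / M | dawn run: time / s | dawn run: [target] / M |
|---|---|---|---|---|---|---|---|
| 9.1 | 0.051 | 9.1 | 0.037 | 9.1 | 0.073 | 9.1 | 0.059 |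
| 28 | 0.134 | 28 | 0.105 | 28 | 0.206 | 28 | 0.199 |
| 53 | 0.250 | 53 | 0.172 | 53 | 0.341 | 53 | 0.340 |
| 84 | 0.340 | 84 | 0.235 | 84 | 0.444 | 84 | 0.489 |
| 120 | 0.393 | 120 | 0.261 | 120 | 0.479 | 120 | 0.629 |

(standard deviation of a reading: 0.006 M)

1. reaction order in [catalyst] at the outset, round the charge of the midnight run, defined at two percent of the substrate turned into target
2. reaction order in [substrate] at the outset, round the charge of the midnight run, defined at two percent of the substrate turned into target (one fixed amount of target, the same in the runs compared)
3. target in the autumn run at 120 s, as a share of the substrate charged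

- Overall: substrate -> target, with catalyst as catalyst.
- Constant volume, constant temperature.
- What is held in complexes is read along with the free species.
- An order is taken over about fifteen percent of the charge, up and down.

Dusk over midnight at 28 s gave an order in catalyst of 1.06 as a reading. For substrate I wrote the rate as a[substrate]/(1 + [substrate]/K), and the dawn-to-noon ratio on the charges gave K = 0.996 M.

Then I put that answer back. Over the stretch the mean [substrate] is the charge minus half the target read, 0.427 M in noon and 1.50 M in dawn. The same ratio now gave 0.832 M. This is the half-rate substrate, the [substrate] where the rate stands at half its ceiling and the outset order at 0.5; the usual term is half-saturation constant. The noon stretch then gave a = 0.0133 s⁻¹, and the midnight charge an outset order of 0.510.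

For autumn I went round the same way, taking the rate at the mean substrate, and the amount turned at 120 s ran 0.936 M, 0.859 M, 0.867 M. Dawn reckoned alike ran 0.872 M, 0.773 M, 0.786 M, but dawn read 0.629 M, a share of 0.800. Applying that share to autumn, I committed to 34.7%.

The weak link was K, since the scatter is 5.71% of the noon reading at 28 s. So I repeated the reckoning on the 53 s readings, which are the pair to watch. With ratio 1.98 and mean substrates 0.394 M and 1.43 M, they gave 0.845 M.

The forecast gave 1 (0.8 to 1.2), 0.5 (0.3 to 0.7) and 35.5% (32.5% to 38.5%), and wrote: “The substrate dependence is saturating.” Its yield stood above mine.

The autumn flask gave 34.4% of its charge at 120 s, and the outset orders round the midnight charge are 1.0 in catalyst and 0.51 in substrate.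

    catalyst + substrate → target + catalyst (9.150 M⁻¹ s⁻¹)
    catalyst + substrate ⇌ idle catalyst-substrate complex, settled at all times (1.290 M⁻¹)
    target → decomposed product (0.004520 s⁻¹)

A fit with the main steps alone left a residual of 8.4 in units of the scatter, and the true steps left 0.85. The half-rate substrate 0.832 M puts the outset order at the autumn charge at 0.294. With a, it puts the midnight rate, where two percent of the substrate has turned, at 0.00536 M s⁻¹, and the rate found there is 0.0056 M s⁻¹.

The readings were generated by integration for substances that don't exist; noise was put on by code.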